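The rate constants are assumed; the run is a simulation.

A slow feed of D into a stirred solution of X is run at rising charges of D, and each flask is read when the feed ends.

| setting | north-east | south-west | south-east |
|---|---|---|---|
| X | 0.050 M | 0.050 M | 0.050 M |
| D | 0.0480 M (fed, over 3.0 min) | 0.0710 M (fed, over 3.0 min) | 0.110 M (fed, over 3.0 min) |
| time | 3.0 min | 3.0 min | 3.0 min |

    X + D → L + Z (k1 = 0.196 M⁻¹ s⁻¹)
    D + L ⇌ D.L, settled at all times (K2 = 2.02 × 10⁵ M⁻¹)
    X + Z → X.Z (k3 = 0.103 M⁻¹ s⁻¹)
    2 D → D2 (k4 = 0.0263 M⁻¹ s⁻¹)

- percent here means X units held: one X.Z counts as two
- a doubled species enters its step squared and goes two at a time
- run time (north-east): 3.0 min

- part of the X that has reacted at the end, north-east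
- part of the X that has reacted at the end, south-west
- part of the X that has reacted at the end, south-east
- what raising the concentration of D from its lowest to its highest value here does to the part of the X that has reacted (changes below 5 percentage points count as none) (it rises / it falls / no change)

The reckoning here turns the constants into times. With 2.02 × 10⁵ M⁻¹, free L stands to D.L as one to 9700, reckoned at the whole north-east charge of D, so each L takes a second D away as D.L, the resting state of L, and one turn of the first step costs two D. A free D then lasts τ = 51.0 s at the charged X, which is shorter than the dosing time 3.0 min. So, as a first reckoning, after about τ free D stands where loss meets feed, and the first step turns once for every two D fed.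

This gives one number, the reach Q: the charge of D, divided by two and by the charge of X, times the part of the dosing time left after τ. It estimates the part of the X that has gone through the first step when the feed ends. Q is 34.4% for north-east, 50.9% for south-west and 78.8% for south-east, so the reacted part should rise, by 44 percentage points.

One number may not be enough. Z has a half-life of 2.2 min towards X.Z by the third step at the charged X, shorter than the dosing time, and that step takes further X, while falling X lengthens τ and works the other way.

The forecast, on the ground that “each L formed immediately traps one D”, gives 38% for north-east, 52% for south-west and 70% for south-east, and says it rises.

The simulation gives 37.8% for north-east, 51.1% for south-west and 68.0% for south-east: it rises, by 30 points. Q stands 3.4 points under the reacted part of north-east and 11 points over that of south-east. A neighbouring flask repeats south-west with 0.018 M of D, and its Q is 12.9%. That flask has reacted 15.9% of its X, with X.Z at 6.83% of the X charged. Counting Z and one of the two X units of each X.Z, the X carried through the first step comes to 12.4%.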